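Retrosynthetic cuts, in order: the O7–CH2 bond of the geranyl ether, the three MOM acetals, O1–C8a (ring C), C4–C4a (aryl ketone), C8–CH2 (C-geranyl), and C3–C4 together with the C2 carbinol (β-keto ester).
Enabling feature: C8a of ring A is ortho to C4a, the carbon that carries the C4 ketone, and next to the geranyl-bearing C8, so a fluorine on C8a is activated by the ketone and marks the one carbon that O1 has to reach.
Forward, ring A is bought as 5-fluororesorcinol, protected and brominated on both carbons flanking fluorine; one C–Br becomes C8–geranyl and the other C4a–acyl, so no choice between fluorine-flanked and oxygen-flanked carbons is left to a deprotonation.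
Ring B comes from 4'-hydroxyacetophenone; the only stereocentre (future C2) is set by Noyori asymmetric transfer hydrogenation of a β-keto ester and carried as a silyl-protected (S)-β-hydroxy Weinreb amide.
After the fragments are joined and the silyl group is removed, ring C, the only ring made, closes by alkoxide displacement of fluoride with the C2–O bond intact.
Acid then frees the three phenols and the most acidic one, on C7, is geranylated last.

Key step: step 11

Remark: flavanone numbering (O1, C2–C4, C4a, C5–C8, C8a, ring B primed) is used for the target and for the atoms of intermediates that end up in it; geranyl is (2E)-3,7-dimethylocta-2,6-dien-1-yl and MOM is methoxymethyl.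

Step 1
Reactants: 1 5-fluororesorcinol
Product: 2 1-fluoro-3,5-bis(methoxymethoxy)benzene
Conditions: NaH (2.4 equiv), MOMCl (2.4 equiv), DMF, 0 °C → rt
Reagents that add atoms: chloromethyl methyl ether (MOMCl), COCCl
Why: Double Williamson etherification of the sodium resorcinolate with the reactive α-chloro ether should give the bis-acetal, which withstands the organolithium and alkoxide chemistry ahead and leaves with the third MOM group at the end.

Step 2
Reactants: 2 1-fluoro-3,5-bis(methoxymethoxy)benzene
Product: 3 2,4-dibromo-3-fluoro-1,5-bis(methoxymethoxy)benzene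
Conditions: NBS (2.05 equiv), MeCN, 0 °C → rt
Reagents that add atoms: N-bromosuccinimide (NBS), O=C1CCC(=O)N1Br
Why: Electrophilic aromatic bromination is expected para to each acetal oxygen, that is on the two equivalent carbons flanking fluorine, while the carbon between the two oxygens (future C6) is the slowest site, as in the 2,6-dihalogenation of other 1-substituted 3,5-dialkoxybenzenes.

Step 3
Reactants: 3 2,4-dibromo-3-fluoro-1,5-bis(methoxymethoxy)benzene; 4 geranyl bromide
Product: 7 2-bromo-3-fluoro-4-geranyl-1,5-bis(methoxymethoxy)benzene, via aryllithium 5 (not isolated), via arylcopper 6 (not isolated)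
Conditions: n-BuLi (1.0 equiv), THF, −78 °C; CuBr·SMe2 (1.0 equiv, in Me2S/THF), −78 °C; 4, −78 → 0 °C
Reagents that add atoms: none
Why: Bromine–lithium exchange on one of the two equivalent C–Br bonds, transmetalation to the arylcopper and SN2 allylation by the primary allylic bromide (copper-mediated aryl–allyl coupling) should install the geranyl group with its E double bond untouched, the early transfer to copper forestalling loss of LiF from the ortho-fluoroaryllithium.

Step 4
Reactants: 8 4'-hydroxyacetophenone
Product: 9 4'-(methoxymethoxy)acetophenone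
Conditions: MOMCl (1.3 equiv), K2CO3, acetone, rt
Reagents that add atoms: chloromethyl methyl ether (MOMCl), COCCl
Why: Williamson etherification of the acidic para-acyl phenol masks the future C4' hydroxyl with the same acetal as on ring A, so that one acid step can free all three phenols.

Step 5
Reactants: 9 4'-(methoxymethoxy)acetophenone
Product: 10 ethyl 3-[4-(methoxymethoxy)phenyl]-3-oxopropanoate
Conditions: NaH (2.5 equiv), (EtO)2CO (3 equiv), THF, reflux; AcOH quench
Reagents that add atoms: diethyl carbonate, CCOC(=O)OCC
Why: Crossed Claisen condensation of the methyl ketone enolate with the non-enolisable carbonate forms the future C3–C4 bond and is driven forward by deprotonation of the β-keto ester.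

Step 6
Reactants: 10 ethyl 3-[4-(methoxymethoxy)phenyl]-3-oxopropanoate
Product: 11 ethyl (3S)-3-hydroxy-3-[4-(methoxymethoxy)phenyl]propanoate
Conditions: RuCl(p-cymene)[(S,S)-TsDPEN] (1 mol %), HCO2H/Et3N (5:2), EtOAc, 30 °C
Reagents that add atoms: none
Why: In this Noyori asymmetric transfer hydrogenation the (S,S)-TsDPEN ruthenium hydride reduces the aryl ketone through an outer-sphere six-membered transition state with the aryl group held under the cymene ligand, the facial sense that gives (S)-1-arylethanols from acetophenones and here the (S)-carbinol (aryl still outranks the CH2 branch), which becomes C2 of the target.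

Step 7
Reactants: 11 ethyl (3S)-3-hydroxy-3-[4-(methoxymethoxy)phenyl]propanoate
Product: 12 (3S)-3-hydroxy-N-methoxy-N-methyl-3-[4-(methoxymethoxy)phenyl]propanamide
Conditions: MeNH(OMe)·HCl (1.6 equiv), iPrMgCl (4.5 equiv), THF, −20 → 0 °C
Reagents that add atoms: N,O-dimethylhydroxylamine hydrochloride, CNOC.Cl
Why: Aminolysis of the ester by the chloromagnesium amide of N,O-dimethylhydroxylamine (Weinreb amide formation) tolerates the free hydroxyl as its magnesium alkoxide and leaves the β stereocentre untouched.

Step 8
Reactants: 12 (3S)-3-hydroxy-N-methoxy-N-methyl-3-[4-(methoxymethoxy)phenyl]propanamide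
Product: 13 (3S)-3-(tert-butyldimethylsilyloxy)-N-methoxy-N-methyl-3-[4-(methoxymethoxy)phenyl]propanamide
Conditions: TBSCl, imidazole, DMF, rt
Reagents that add atoms: tert-butyldimethylsilyl chloride (TBSCl), CC(C)(C)[Si](C)(C)Cl
Why: Imidazole-promoted silylation of the secondary benzylic alcohol removes the acidic proton that would otherwise consume the aryllithium of the next step.

Step 9
Reactants: 7 2-bromo-3-fluoro-4-geranyl-1,5-bis(methoxymethoxy)benzene; 13 (3S)-3-(tert-butyldimethylsilyloxy)-N-methoxy-N-methyl-3-[4-(methoxymethoxy)phenyl]propanamide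
Product: 16 (3S)-3-(tert-butyldimethylsilyloxy)-1-[2-fluoro-3-geranyl-4,6-bis(methoxymethoxy)phenyl]-3-[4-(methoxymethoxy)phenyl]propan-1-one, via aryllithium 14 (not isolated), via lithium hemiaminal 15 (not isolated)
Conditions: 7, n-BuLi (1.0 equiv), THF, −78 °C; 13 in THF, −78 → −50 °C; aq. NH4Cl
Reagents that add atoms: none
Why: Bromine–lithium exchange places lithium on the carbon flanked by fluorine and an acetal oxygen without regiochemical ambiguity, and addition to the Weinreb amide stops at the chelated tetrahedral lithium adduct (Weinreb ketone synthesis), which releases the aryl ketone only on work-up.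

Step 10
Reactants: 16 (3S)-3-(tert-butyldimethylsilyloxy)-1-[2-fluoro-3-geranyl-4,6-bis(methoxymethoxy)phenyl]-3-[4-(methoxymethoxy)phenyl]propan-1-one
Product: 17 (3S)-1-[2-fluoro-3-geranyl-4,6-bis(methoxymethoxy)phenyl]-3-hydroxy-3-[4-(methoxymethoxy)phenyl]propan-1-one
Conditions: HF·pyridine, pyridine, THF, 0 °C → rt
Reagents that add atoms: none
Why: Fluoride-driven cleavage of the Si–O bond in a pyridine-buffered, non-basic medium should free the β-hydroxy ketone without retro-aldol cleavage, dehydration or loss of the aryl acetals.

Step 11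
Reactants: 17 (3S)-1-[2-fluoro-3-geranyl-4,6-bis(methoxymethoxy)phenyl]-3-hydroxy-3-[4-(methoxymethoxy)phenyl]propan-1-one
Product: 20 (2S)-8-geranyl-5,7-bis(methoxymethoxy)-2-[4-(methoxymethoxy)phenyl]chroman-4-one, via potassium alkoxide 18 (not isolated), via Meisenheimer adduct 19 (not isolated)
Conditions: KOtBu (1.05 equiv), THF, −40 → 0 °C; aq. NH4Cl
Reagents that add atoms: none
Why: KOtBu reversibly turns the C2 hydroxyl into potassium alkoxide 18, which adds to the fluorine-bearing C8a to give Meisenheimer anion 19 with its charge spread over C4a and the C4 carbonyl oxygen, and fluoride then leaves, an addition–elimination nucleophilic aromatic substitution of the kind known for β-alkoxides of ortho-fluoroaryl ketones closing to chroman-4-ones. Ring C, the only ring formed, closes as a six-membered ring, 6-exo-trig if the C8a=C8 bond is counted as the π bond attacked (6-endo-trig if the C8a=C4a bond that passes the charge to the ketone is counted), and the short tether lets oxygen approach C8a from above the ring plane. No stereocentre is created, and C2 keeps its (S) configuration because its C–O bond is never broken. The step needs ring closure to outrun retro-aldol cleavage, dehydration through the C3 enolate and base-induced reopening of the flavanone: the ortho ketone and the electronegative fluorine speed the rate-limiting addition, the acetal oxygens on C5 and C7 are meta to C8a and so cannot push charge onto it, and the single cold equivalent of base ends as inert KF, so the product is not left in a basic medium. Site selectivity is not in question, since fluorine is the only leaving group on ring A and sits on the one carbon that O1 has to join.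

Step 12
Reactants: 20 (2S)-8-geranyl-5,7-bis(methoxymethoxy)-2-[4-(methoxymethoxy)phenyl]chroman-4-one
Product: 21 (2S)-8-geranylnaringenin
Conditions: aq. HCl (3 M)/MeOH, rt → 40 °C
Reagents that add atoms: none
Why: Acid-catalysed transacetalisation to methanol (acetal solvolysis) removes the three MOM groups as dimethoxymethane, the C5 acetal first because of the neighbouring carbonyl, under conditions mild enough that the trisubstituted alkenes and the C2–O bond should be left alone.

Step 13
Reactants: 21 (2S)-8-geranylnaringenin; 4 geranyl bromide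
Product: 22 (2S)-8-geranyl-7-(geranyloxy)-5-hydroxy-2-(4-hydroxyphenyl)chroman-4-one (CNP0103685.1)
Conditions: 4 (1.05 equiv), KHCO3 (1.2 equiv), DMF, rt
Reagents that add atoms: none
Why: In this Williamson etherification KHCO3 should ionise only the C7 hydroxyl, the most acidic because it is para to the C4 carbonyl, while the C5 hydroxyl is hydrogen-bonded to that carbonyl and the C4' hydroxyl is an ordinary phenol, and so weak a base should not open ring C by β-elimination, so C2 stays (S).

Compound list
1 | 5-fluororesorcinol (5-fluorobenzene-1,3-diol) | Oc1cc(O)cc(F)c1 | starting material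
2 | 1-fluoro-3,5-bis(methoxymethoxy)benzene | COCOc1cc(F)cc(OCOC)c1 | intermediate
3 | 2,4-dibromo-3-fluoro-1,5-bis(methoxymethoxy)benzene | COCOc1cc(OCOC)c(Br)c(F)c1Br | intermediate
4 | geranyl bromide, (2E)-1-bromo-3,7-dimethylocta-2,6-diene | CC(C)=CCC/C(C)=C/CBr | starting material
5 | aryllithium: [3-bromo-2-fluoro-4,6-bis(methoxymethoxy)phenyl]lithium (not isolated) | [Li]c1c(F)c(Br)c(OCOC)cc1OCOC | intermediate
6 | arylcopper: [3-bromo-2-fluoro-4,6-bis(methoxymethoxy)phenyl]copper (not isolated) | [Cu]c1c(F)c(Br)c(OCOC)cc1OCOC | intermediate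
7 | 2-bromo-3-fluoro-4-geranyl-1,5-bis(methoxymethoxy)benzene | COCOc1cc(OCOC)c(C/C=C(\C)CCC=C(C)C)c(F)c1Br | intermediate
8 | 4'-hydroxyacetophenone | CC(=O)c1ccc(O)cc1 | starting material
9 | 4'-(methoxymethoxy)acetophenone | CC(=O)c1ccc(OCOC)cc1 | intermediate
10 | ethyl 3-[4-(methoxymethoxy)phenyl]-3-oxopropanoate | CCOC(=O)CC(=O)c1ccc(OCOC)cc1 | intermediate
11 | ethyl (3S)-3-hydroxy-3-[4-(methoxymethoxy)phenyl]propanoate | O[C@H](c1ccc(OCOC)cc1)CC(=O)OCC | intermediate
12 | (3S)-3-hydroxy-N-methoxy-N-methyl-3-[4-(methoxymethoxy)phenyl]propanamide | O[C@H](c1ccc(OCOC)cc1)CC(=O)N(C)OC | intermediate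
13 | (3S)-3-(tert-butyldimethylsilyloxy)-N-methoxy-N-methyl-3-[4-(methoxymethoxy)phenyl]propanamide | CC(C)(C)[Si](C)(C)O[C@H](c1ccc(OCOC)cc1)CC(=O)N(C)OC | intermediate
14 | aryllithium: [2-fluoro-3-geranyl-4,6-bis(methoxymethoxy)phenyl]lithium (not isolated) | [Li]c1c(F)c(C/C=C(\C)CCC=C(C)C)c(OCOC)cc1OCOC | intermediate
15 | lithium hemiaminal: tetrahedral adduct of 14 to the amide carbonyl of 13, new carbinol centre undefined (not isolated) | CC(C)(C)[Si](C)(C)O[C@H](c1ccc(OCOC)cc1)CC(O[Li])(N(C)OC)c1c(F)c(C/C=C(\C)CCC=C(C)C)c(OCOC)cc1OCOC | intermediate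
16 | (3S)-3-(tert-butyldimethylsilyloxy)-1-[2-fluoro-3-geranyl-4,6-bis(methoxymethoxy)phenyl]-3-[4-(methoxymethoxy)phenyl]propan-1-one | CC(C)(C)[Si](C)(C)O[C@H](c1ccc(OCOC)cc1)CC(=O)c1c(F)c(C/C=C(\C)CCC=C(C)C)c(OCOC)cc1OCOC | intermediate
17 | (3S)-1-[2-fluoro-3-geranyl-4,6-bis(methoxymethoxy)phenyl]-3-hydroxy-3-[4-(methoxymethoxy)phenyl]propan-1-one | O[C@H](c1ccc(OCOC)cc1)CC(=O)c1c(F)c(C/C=C(\C)CCC=C(C)C)c(OCOC)cc1OCOC | intermediate
18 | potassium alkoxide of 17 (not isolated) | [K+].[O-][C@H](c1ccc(OCOC)cc1)CC(=O)c1c(F)c(C/C=C(\C)CCC=C(C)C)c(OCOC)cc1OCOC | intermediate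
19 | Meisenheimer adduct: potassium dienolate with O1 and F both on C8a, C8a configuration undefined (not isolated) | [K+].COCOC1=CC(OCOC)=C(C/C=C(\C)CCC=C(C)C)C2(F)O[C@H](c3ccc(OCOC)cc3)CC([O-])=C12 | intermediate
20 | (2S)-8-geranyl-5,7-bis(methoxymethoxy)-2-[4-(methoxymethoxy)phenyl]chroman-4-one | COCOc1cc(OCOC)c2c(c1C/C=C(\C)CCC=C(C)C)O[C@H](c1ccc(OCOC)cc1)CC2=O | intermediate
21 | (2S)-8-geranylnaringenin, (2S)-8-geranyl-5,7-dihydroxy-2-(4-hydroxyphenyl)chroman-4-one | Oc1cc(O)c2c(c1C/C=C(\C)CCC=C(C)C)O[C@H](c1ccc(O)cc1)CC2=O | intermediate
22 | (2S)-8-geranyl-7-(geranyloxy)-5-hydroxy-2-(4-hydroxyphenyl)chroman-4-one (CNP0103685.1) | CC(C)=CCC/C(C)=C/COc1cc(O)c2c(c1C/C=C(\C)CCC=C(C)C)O[C@H](c1ccc(O)cc1)CC2=O | target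

Total step count: 13.
Longest linear sequence: 10 steps (steps 4–13, from 8); steps 1–3 form the ring-A branch that joins at step 9.

Steps most likely to fail

Step 11. The alkoxide may fragment by retro-aldol reaction, or the C3 enolate may expel hydroxide, faster than oxygen adds to the hindered, electron-rich C8a, and re-aldolisation of the fragments would erode the enantiopurity. The fallback sets out from silyl ether 16 and avoids both the free alcohol and the alkoxide base. Anhydrous tetrabutylammonium fluoride in THF at 0 °C should remove the silyl group and unmask the oxygen, next to the aryl fluoride, as the tetrabutylammonium alkoxide of 17 F1. This is expected to close onto C8a at once, and the fluoride it expels carries the desilylation on, so only a small standing amount of a weakly basic fluoride is present. Fluoride-triggered aromatic substitution of silyl ethers on activated aryl fluorides is known chemistry. The route is rejoined at 20.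

Step 9. Loss of LiF from the ortho-fluoroaryllithium (aryne formation), or deprotonation of the amide at C3 with β-elimination of the silyloxy group, may outpace the slow acylation of a doubly ortho-substituted aryllithium. The fallback sets out from 13 and replaces the amide by a far more reactive electrophile. Reduction with iBu2AlH in THF at −78 °C should give (3S)-3-(tert-butyldimethylsilyloxy)-3-[4-(methoxymethoxy)phenyl]propanal F2. This aldehyde is expected to take up aryllithium 14 (from 7 as before) within minutes at −78 °C and give (3S)-3-(tert-butyldimethylsilyloxy)-1-[2-fluoro-3-geranyl-4,6-bis(methoxymethoxy)phenyl]-3-[4-(methoxymethoxy)phenyl]propan-1-ol F3 as a mixture of C1 epimers. Oxidation with Dess–Martin periodinane (NaHCO3, CH2Cl2) removes the new stereocentre and rejoins the route at 16.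

Step 12. Protonation of a geranyl double bond with ring closure by the neighbouring C7 hydroxyl (chroman formation), or acid-promoted opening of ring C with loss of configuration at C2, may compete with acetal solvolysis. The fallback sets out from 20 and exchanges the acetals for silyl groups without protic acid. TMSOTf with 2,2'-bipyridyl in MeCN at 0 °C converts aryl MOM ethers into aryl trimethylsilyl ethers and should give (2S)-8-geranyl-5,7-bis(trimethylsilyloxy)-2-[4-(trimethylsilyloxy)phenyl]chroman-4-one F4. Stirring with water at neutral pH then hydrolyses the silyl ethers and rejoins the route at 21.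

Further compounds
F1 | step 11 | tetrabutylammonium alkoxide of 17 | CCCC[N+](CCCC)(CCCC)CCCC.[O-][C@H](c1ccc(OCOC)cc1)CC(=O)c1c(F)c(C/C=C(\C)CCC=C(C)C)c(OCOC)cc1OCOC
F2 | step 9 | (3S)-3-(tert-butyldimethylsilyloxy)-3-[4-(methoxymethoxy)phenyl]propanal | CC(C)(C)[Si](C)(C)O[C@H](c1ccc(OCOC)cc1)CC=O
F3 | step 9 | (3S)-3-(tert-butyldimethylsilyloxy)-1-[2-fluoro-3-geranyl-4,6-bis(methoxymethoxy)phenyl]-3-[4-(methoxymethoxy)phenyl]propan-1-ol (C1 epimers) | CC(C)(C)[Si](C)(C)O[C@H](c1ccc(OCOC)cc1)CC(O)c1c(F)c(C/C=C(\C)CCC=C(C)C)c(OCOC)cc1OCOC
F4 | step 12 | (2S)-8-geranyl-5,7-bis(trimethylsilyloxy)-2-[4-(trimethylsilyloxy)phenyl]chroman-4-one | C[Si](C)(C)Oc1cc(O[Si](C)(C)C)c2c(c1C/C=C(\C)CCC=C(C)C)O[C@H](c1ccc(O[Si](C)(C)C)cc1)CC2=O
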